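**Plan**

Germacrane numbering is used: carbocycle C1–C10; lactone O–C6 and C7–C11–C12(=O); C13 the exocyclic methylene; C14 the CO2Me carbon on C10; C15 the methyl on C4.
Retrosynthetic cuts, in order: the O8–acyl and O9–acetyl bonds and C11=C13; then the ring bond C9–C10, which opens the ten-membered ring; then C1=C10 (Wittig), C7–C8 (radical conjugate addition), C6–C7 with the lactone C–O bond (alkynylation, lactonisation), C5–C6 (formylation) and C4–C15 (carbometalation).
Forward: the five-membered lactone is made first as a butenolide, the L-tartrate dioxolane is attached at C7–C8, the chain is extended to C10, and the ten-membered ring is closed last at C9–C10; the methylene and the two esters follow.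
Enabling feature: ring atoms C8 and C9 carry a trans (threo) diol, 8S,9S, and each is flanked by a ring C–C bond (C7–C8 and C9–C10). This is L-tartaric acid with one carboxyl sitting on each of those bonds, so each carboxyl can leave as CO2 to give the radical that makes that bond, the second one closing the C1–C10 ring.
Stereochemistry: C6 from a catalyst-controlled alkynylation; C7 from C6 (addition anti to the butenolide substituent); C8 and C9 from L-tartrate, relayed through the trans-dioxolane; E-C4=C5 from syn-carboalumination; ring-cis C1=C10 from a Z-selective iodo-Wittig reaction with retention at nickel.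

Key step: step 13

Assumption: (S,S)-ProPhenol is taken to give the 4R alcohol 8; if the sense of induction is the opposite, the equally available (R,R)-ligand is used and nothing else changes.

**Route**

Step 1
Reactants: 1 pent-4-yn-1-ol
Product: 2 tert-butyldimethyl(pent-4-yn-1-yloxy)silane
Conditions: TBSCl, imidazole, DMF, rt
Reagents that add atoms: tert-butyldimethylsilyl chloride, CC(C)(C)[Si](C)(C)Cl
Why: Silyl ether formation (Corey protocol) in which imidazole-activated TBSCl silylates the primary alcohol and leaves the terminal alkyne untouched.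

Step 2
Reactants: 2 tert-butyldimethyl(pent-4-yn-1-yloxy)silane
Product: 4 (E)-tert-butyl[(5-iodo-4-methylpent-4-en-1-yl)oxy]dimethylsilane, via alkenyldimethylalane 3 (not isolated)
Conditions: AlMe3 (2.5 equiv), Cp2ZrCl2 (0.25 equiv), CH2Cl2, 0 °C to rt; then I2, THF, −30 to 0 °C
Reagents that add atoms: trimethylaluminium, C[Al](C)C; iodine, II
Why: Negishi zirconium-catalysed carboalumination adds CH3 and aluminium syn across the terminal alkyne with CH3 on the internal carbon, and iodinolysis of the C–Al bond with retention gives the E-iodide that fixes the geometry of the future C4=C5 bond.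

Step 3
Reactants: 4 (E)-tert-butyl[(5-iodo-4-methylpent-4-en-1-yl)oxy]dimethylsilane
Product: 6 (E)-6-(tert-butyldimethylsilyloxy)-3-methylhex-2-enal, via alkenyllithium 5 (not isolated)
Conditions: t-BuLi (2.1 equiv), Et2O, −78 °C; then DMF, −78 to 0 °C; H2O quench
Reagents that add atoms: N,N-dimethylformamide, CN(C)C=O
Why: Iodine–lithium exchange proceeds with retention of olefin geometry and the alkenyllithium is formylated by DMF (Bouveault formylation), giving the E-enal that carries C1 to C6.

Step 4
Reactants: 6 (E)-6-(tert-butyldimethylsilyloxy)-3-methylhex-2-enal; 7 methyl propiolate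
Product: 8 methyl (4R,5E)-9-(tert-butyldimethylsilyloxy)-4-hydroxy-6-methylnon-5-en-2-ynoate
Conditions: (S,S)-ProPhenol (20 mol %), Me2Zn (3 equiv), 7 (3 equiv), toluene, 0 to 4 °C; aqueous NH4Cl work-up
Reagents that add atoms: none
Why: Trost zinc–ProPhenol asymmetric alkynylation, in which the dinuclear zinc alkoxide binds the enal and the zinc acetylide of methyl propiolate and delivers the alkyne to one carbonyl face, sets C6 (4R in the ynoate).

Step 5
Reactants: 8 methyl (4R,5E)-9-(tert-butyldimethylsilyloxy)-4-hydroxy-6-methylnon-5-en-2-ynoate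
Product: 10 (5S)-5-[(1E)-5-(tert-butyldimethylsilyloxy)-2-methylpent-1-en-1-yl]furan-2(5H)-one, via (Z)-hydroxy dienoate 9 (not isolated)
Conditions: H2 (1 atm), Pd/CaCO3 poisoned with Pb(OAc)2 (Lindlar catalyst), quinoline, EtOAc, rt; then PPTS (5 mol %), CH2Cl2, rt
Reagents that add atoms: none
Why: Lindlar cis-semihydrogenation gives the Z-γ-hydroxy enoate, whose hydroxyl lies next to the ester and closes to the butenolide under mild acid without touching the carbinol centre (the descriptor changes to S only through CIP priorities) or the trisubstituted olefin.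

Step 6
Reactants: 11 dimethyl 2,3-O-isopropylidene-L-tartrate
Product: 12 (4R,5R)-5-(methoxycarbonyl)-2,2-dimethyl-1,3-dioxolane-4-carboxylic acid
Conditions: KOH (1.0 equiv), MeOH, rt; aqueous HCl work-up (pH 2)
Reagents that add atoms: potassium hydroxide, [K+].[OH-]
Why: Monosaponification of a symmetric diester works because the first carboxylate slows hydrolysis of the second ester, and as the diester is C2-symmetric either ester gives the same acid with both centres untouched.

Step 7
Reactants: 12 (4R,5R)-5-(methoxycarbonyl)-2,2-dimethyl-1,3-dioxolane-4-carboxylic acid; 10 (5S)-5-[(1E)-5-(tert-butyldimethylsilyloxy)-2-methylpent-1-en-1-yl]furan-2(5H)-one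
Product: 13 methyl (4R,5S)-5-[(2R,3S)-2-[(1E)-5-(tert-butyldimethylsilyloxy)-2-methylpent-1-en-1-yl]-5-oxooxolan-3-yl]-2,2-dimethyl-1,3-dioxolane-4-carboxylate
Conditions: 12 (1.5 equiv), Ir[dF(CF3)ppy]2(dtbbpy)PF6 (2 mol %), K2HPO4 (1.2 equiv), DMF, blue LEDs, rt
Reagents that add atoms: none
Why: In this photoredox decarboxylative Giese addition the excited iridium photocatalyst oxidises the carboxylate, loss of CO2 gives the C8 dioxolanyl radical, and this adds to the butenolide β-carbon anti to the C6 alkenyl group (sets C7, trans lactone) and forms its bond trans to the C9 ester on the dioxolane (sets C8), before reduction and protonation of the lactone α-radical.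

Step 8
Reactants: 13 silyl ether (Giese adduct)
Product: 14 methyl (4R,5S)-5-[(2R,3S)-2-[(1E)-5-hydroxy-2-methylpent-1-en-1-yl]-5-oxooxolan-3-yl]-2,2-dimethyl-1,3-dioxolane-4-carboxylate
Conditions: HF·pyridine, pyridine, THF, 0 °C to rt
Reagents that add atoms: none
Why: Fluoride-mediated desilylation under buffered acidic conditions removes the primary TBS ether and leaves acetonide, lactone and methyl ester intact.

Step 9
Reactants: 14 primary alcohol
Product: 15 methyl (4R,5S)-5-[(2R,3S)-2-[(1E)-2-methyl-5-oxopent-1-en-1-yl]-5-oxooxolan-3-yl]-2,2-dimethyl-1,3-dioxolane-4-carboxylate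
Conditions: Dess–Martin periodinane, pyridine, CH2Cl2, 0 °C to rt
Reagents that add atoms: none
Why: Dess–Martin oxidation converts the primary alcohol into the C1 aldehyde under near-neutral conditions without epimerising the α-alkoxy ester or moving the olefin.

Step 10
Reactants: 15 aldehyde
Product: 16 methyl (4R,5S)-5-[(2R,3S)-2-[(1E,5Z)-6-iodo-7-methoxy-2-methyl-7-oxohepta-1,5-dien-1-yl]-5-oxooxolan-3-yl]-2,2-dimethyl-1,3-dioxolane-4-carboxylate
Conditions: Ph3P=CHCO2Me, N-iodosuccinimide, MeCN, −20 °C; then K2CO3 and 15, −20 °C to rt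
Reagents that add atoms: methyl (triphenylphosphoranylidene)acetate, COC(=O)C=P(c1ccccc1)(c1ccccc1)c1ccccc1; N-iodosuccinimide, O=C1CCC(=O)N1I
Why: Wittig olefination with the ester-stabilised ylide iodinated in the flask places the ester trans to the alkyl chain, so iodine ends up cis to C2 (Z-iodoenoate), the geometry needed for the ring-cis C1=C10 bond.

Step 11
Reactants: 16 diester (Z)-iodoenoate
Product: 17 (4R,5S)-5-[(2R,3S)-2-[(1E,5Z)-6-iodo-7-methoxy-2-methyl-7-oxohepta-1,5-dien-1-yl]-5-oxooxolan-3-yl]-2,2-dimethyl-1,3-dioxolane-4-carboxylic acid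
Conditions: Me3SnOH (4 equiv), ClCH2CH2Cl, 60 °C; dilute aqueous HCl wash
Reagents that add atoms: trimethyltin hydroxide, C[Sn](C)(C)O
Why: Trimethyltin hydroxide ester hydrolysis should select the unhindered methyl ester activated by its α-oxygen over the conjugated iodine-flanked ester, any opened lactone re-closes on acidic work-up, and the C9 centre is planarised in step 13 in any case.

Step 12
Reactants: 17 carboxylic acid
Product: 18 1,3-dioxoisoindolin-2-yl (4R,5S)-5-[(2R,3S)-2-[(1E,5Z)-6-iodo-7-methoxy-2-methyl-7-oxohepta-1,5-dien-1-yl]-5-oxooxolan-3-yl]-2,2-dimethyl-1,3-dioxolane-4-carboxylate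
Conditions: N-hydroxyphthalimide, DIC, DMAP (5 mol %), CH2Cl2, 0 °C to rt; used without delay
Reagents that add atoms: N-hydroxyphthalimide, O=C1c2ccccc2C(=O)N1O
Why: Carbodiimide (Steglich-type) coupling with N-hydroxyphthalimide gives the redox-active ester under neutral conditions that leave the iodoalkene and the lactone untouched.

Step 13
Reactants: 18 seco redox-active ester with (Z)-iodoenoate
Product: 19 methyl (1(10)E,4E,6R,7S,8S,9S)-8,9-(isopropylidenedioxy)-germacra-1(10),4-dien-12,6-olid-14-oate (C2 and C9 cis on C1=C10)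
Conditions: NiCl2·glyme (20 mol %), 2,2'-bipyridine (24 mol %), AgNO3 (0.3 equiv), LiCl, DMF, Mg anode, reticulated vitreous carbon cathode, undivided cell, constant current, rt, 18 added by syringe pump (about 2 mM)
Reagents that add atoms: none
Why: Proposed new method: cathodically generated zerovalent nickel on bipyridine inserts into the C10–I bond, the alkenylnickel is reduced to the monovalent state and passes an electron to the N-acyloxyphthalimide, which breaks down to phthalimide anion, CO2 and the C9 dioxolanyl radical; capture of this radical by divalent alkenylnickel and reductive elimination from trivalent nickel form C9–C10, the closest known reaction being the intermolecular nickel-electrocatalysed decarboxylative alkenylation of redox-active esters with alkenyl halides, which accepts tartrate-type dioxolanyl esters but has not been used to close a medium ring. The ten-membered carbocycle closes in an endo sense (C1 and C10 of the olefin both lie in the new ring) by radical capture at a metal and not through a strained polar transition state, and slow addition keeps the substrate dilute so that ring closure can outrun coupling between molecules. The new C9 centre is set by the resident C8 centre through the dioxolane: the planarised radical can be bonded on only one of two faces, and the trans-fused bicycle (C7–C8–C9–C10 torsion of roughly 90–150°) should be reached more easily than the cis-fused one, which needs a nearly eclipsed ring torsion. The step needs retention of the iodoalkene geometry, which oxidative addition and reductive elimination at nickel preserve, so that C2 and C9 end up cis on C1=C10; it also needs the radical to meet nickel before anything else, which is helped by the turn imposed by the E-C4=C5 olefin and the trans lactone and by the absence of a good radical acceptor, since the lactone still lacks its methylene and the other olefins are trisubstituted.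

Step 14
Reactants: 19 ten-membered lactone acetonide
Product: 21 (11R)-11-(dimethylaminomethyl) derivative of 19, via lithium enolate 20 (not isolated)
Conditions: LiN(SiMe3)2 (1.1 equiv), THF, −78 °C; then CH2=NMe2+ I−, −78 to 0 °C
Reagents that add atoms: N,N-dimethylmethyleneiminium iodide (Eschenmoser's salt), C=[N+](C)C.[I-]
Why: Kinetic enolisation of the lactone, the only carbonyl with α-hydrogens, and Mannich reaction of the enolate with Eschenmoser's salt install C13, attack anti to the C7 substituent giving the 11R amine, a centre that is removed in the next step.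

Step 15
Reactants: 21 Mannich base
Product: 23 methyl (1(10)E,4E,6R,7S,8S,9S)-8,9-(isopropylidenedioxy)-germacra-1(10),4,11(13)-trien-12,6-olid-14-oate, via ammonium iodide 22 (not isolated)
Conditions: MeI, THF, rt; then aqueous NaHCO3, EtOAc, rt
Reagents that add atoms: none
Why: Quaternisation of the amine and base-induced E1cB (Hofmann-type) elimination of trimethylamine give the α-methylene lactone.

Step 16
Reactants: 23 methylene lactone acetonide
Product: 24 methyl (1(10)E,4E,6R,7R,8S,9S)-8,9-dihydroxygermacra-1(10),4,11(13)-trien-12,6-olid-14-oate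
Conditions: AcOH/H2O (4:1), 40 °C
Reagents that add atoms: none
Why: Acid-catalysed acetal hydrolysis cleaves the strained trans-fused dioxolane with aqueous acetic acid under conditions that the methyl enoate and the methylene lactone tolerate.

Step 17
Reactants: 24 8,9-diol
Product: 25 methyl (1(10)E,4E,6R,7R,8S,9S)-9-acetoxy-8-hydroxygermacra-1(10),4,11(13)-trien-12,6-olid-14-oate
Conditions: AcCl (1.05 equiv), 2,4,6-collidine, CH2Cl2, −78 to −40 °C
Reagents that add atoms: acetyl chloride, CC(=O)Cl
Why: Kinetically controlled acyl transfer at low temperature is expected to go to O9, which is flanked by the sp2 carbon C10 and hydrogen-bonded to the C14 carbonyl, rather than to O8, which lies between two sp3 methine carbons and syn to the lactone.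

Step 18
Reactants: 26 methyl 2-(hydroxymethyl)acrylate
Product: 27 methyl 2-[(tert-butyldimethylsilyloxy)methyl]acrylate
Conditions: TBSCl, imidazole, DMF, 0 °C to rt
Reagents that add atoms: tert-butyldimethylsilyl chloride, CC(C)(C)[Si](C)(C)Cl
Why: Silyl ether formation on the primary allylic alcohol masks the hydroxyl for the later esterification.

Step 19
Reactants: 27 methyl 2-[(tert-butyldimethylsilyloxy)methyl]acrylate
Product: 28 2-[(tert-butyldimethylsilyloxy)methyl]acrylic acid
Conditions: LiOH·H2O, THF/H2O, 0 °C; dilute aqueous HCl to pH 4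
Reagents that add atoms: lithium hydroxide, [Li+].[OH-]
Why: Saponification with LiOH frees the acid while the primary TBS ether survives cold aqueous base and brief mild acidification.

Step 20
Reactants: 28 2-[(tert-butyldimethylsilyloxy)methyl]acrylic acid; 25 9-acetate 8-alcohol
Product: 30 methyl (1(10)E,4E,6R,7S,8S,9S)-9-acetoxy-8-{2-[(tert-butyldimethylsilyloxy)methyl]acryloyloxy}germacra-1(10),4,11(13)-trien-12,6-olid-14-oate, via mixed anhydride 29 (not isolated)
Conditions: 2,4,6-trichlorobenzoyl chloride, Et3N, toluene, rt; then 25, DMAP, toluene, rt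
Reagents that add atoms: none
Why: In this Yamaguchi esterification the mixed anhydride acylates DMAP and then the hindered secondary O8 hydroxyl, and a short reaction time at room temperature limits acetyl migration from O9.

Step 21
Reactants: 30 silyl-protected target
Product: 31 CNP0291058.1, methyl (1(10)E,4E,6R,7S,8S,9S)-9-acetoxy-8-[2-(hydroxymethyl)acryloyloxy]germacra-1(10),4,11(13)-trien-12,6-olid-14-oate
Conditions: HF·pyridine, pyridine, THF, 0 °C
Reagents that add atoms: none
Why: Desilylation with buffered HF·pyridine frees the primary alcohol without base, so the allylic acetate, the acrylate ester and the methylene lactone are not attacked.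

**Compound list**

1 | pent-4-yn-1-ol | C#CCCCO | starting material
2 | tert-butyldimethyl(pent-4-yn-1-yloxy)silane | C#CCCCO[Si](C)(C)C(C)(C)C | intermediate
3 | (E)-[5-(tert-butyldimethylsilyloxy)-2-methylpent-1-en-1-yl]dimethylalane (not isolated) | C[Al](C)/C=C(\C)CCCO[Si](C)(C)C(C)(C)C | intermediate
4 | (E)-tert-butyl[(5-iodo-4-methylpent-4-en-1-yl)oxy]dimethylsilane | I/C=C(\C)CCCO[Si](C)(C)C(C)(C)C | intermediate
5 | (E)-[5-(tert-butyldimethylsilyloxy)-2-methylpent-1-en-1-yl]lithium (not isolated) | [Li]/C=C(\C)CCCO[Si](C)(C)C(C)(C)C | intermediate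
6 | (E)-6-(tert-butyldimethylsilyloxy)-3-methylhex-2-enal | O=C/C=C(\C)CCCO[Si](C)(C)C(C)(C)C | intermediate
7 | methyl propiolate | C#CC(=O)OC | starting material
8 | methyl (4R,5E)-9-(tert-butyldimethylsilyloxy)-4-hydroxy-6-methylnon-5-en-2-ynoate | COC(=O)C#C[C@H](O)/C=C(\C)CCCO[Si](C)(C)C(C)(C)C | intermediate
9 | methyl (2Z,4S,5E)-9-(tert-butyldimethylsilyloxy)-4-hydroxy-6-methylnona-2,5-dienoate (not isolated) | COC(=O)/C=C\[C@H](O)/C=C(\C)CCCO[Si](C)(C)C(C)(C)C | intermediate
10 | (5S)-5-[(1E)-5-(tert-butyldimethylsilyloxy)-2-methylpent-1-en-1-yl]furan-2(5H)-one | O=C1C=C[C@H](O1)/C=C(\C)CCCO[Si](C)(C)C(C)(C)C | intermediate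
11 | dimethyl 2,3-O-isopropylidene-L-tartrate | COC(=O)[C@@H]1OC(C)(C)O[C@H]1C(=O)OC | starting material
12 | (4R,5R)-5-(methoxycarbonyl)-2,2-dimethyl-1,3-dioxolane-4-carboxylic acid | COC(=O)[C@@H]1OC(C)(C)O[C@H]1C(=O)O | intermediate
13 | methyl (4R,5S)-5-[(2R,3S)-2-[(1E)-5-(tert-butyldimethylsilyloxy)-2-methylpent-1-en-1-yl]-5-oxooxolan-3-yl]-2,2-dimethyl-1,3-dioxolane-4-carboxylate | COC(=O)[C@@H]1OC(C)(C)O[C@H]1[C@H]2CC(=O)O[C@@H]2/C=C(\C)CCCO[Si](C)(C)C(C)(C)C | intermediate
14 | methyl (4R,5S)-5-[(2R,3S)-2-[(1E)-5-hydroxy-2-methylpent-1-en-1-yl]-5-oxooxolan-3-yl]-2,2-dimethyl-1,3-dioxolane-4-carboxylate | COC(=O)[C@@H]1OC(C)(C)O[C@H]1[C@H]2CC(=O)O[C@@H]2/C=C(\C)CCCO | intermediate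
15 | methyl (4R,5S)-5-[(2R,3S)-2-[(1E)-2-methyl-5-oxopent-1-en-1-yl]-5-oxooxolan-3-yl]-2,2-dimethyl-1,3-dioxolane-4-carboxylate | COC(=O)[C@@H]1OC(C)(C)O[C@H]1[C@H]2CC(=O)O[C@@H]2/C=C(\C)CCC=O | intermediate
16 | methyl (4R,5S)-5-[(2R,3S)-2-[(1E,5Z)-6-iodo-7-methoxy-2-methyl-7-oxohepta-1,5-dien-1-yl]-5-oxooxolan-3-yl]-2,2-dimethyl-1,3-dioxolane-4-carboxylate | COC(=O)[C@@H]1OC(C)(C)O[C@H]1[C@H]2CC(=O)O[C@@H]2/C=C(\C)CC/C=C(\I)C(=O)OC | intermediate
17 | (4R,5S)-5-[(2R,3S)-2-[(1E,5Z)-6-iodo-7-methoxy-2-methyl-7-oxohepta-1,5-dien-1-yl]-5-oxooxolan-3-yl]-2,2-dimethyl-1,3-dioxolane-4-carboxylic acid | OC(=O)[C@@H]1OC(C)(C)O[C@H]1[C@H]2CC(=O)O[C@@H]2/C=C(\C)CC/C=C(\I)C(=O)OC | intermediate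
18 | 1,3-dioxoisoindolin-2-yl ester of 17 (seco redox-active ester) | O=C(ON1C(=O)c2ccccc2C1=O)[C@@H]3OC(C)(C)O[C@H]3[C@H]4CC(=O)O[C@@H]4/C=C(\C)CC/C=C(\I)C(=O)OC | intermediate
19 | methyl (1(10)E,4E,6R,7S,8S,9S)-8,9-(isopropylidenedioxy)-germacra-1(10),4-dien-12,6-olid-14-oate | CC1(C)O[C@H]2[C@H]3CC(=O)O[C@@H]3/C=C(\C)CC/C=C(/C(=O)OC)[C@@H]2O1 | intermediate
20 | lithium enolate of 19 at C11/C12 (not isolated) | CC1(C)O[C@H]2[C@H]3C=C(O[Li])O[C@@H]3/C=C(\C)CC/C=C(/C(=O)OC)[C@@H]2O1 | intermediate
21 | (11R)-11-(dimethylaminomethyl) derivative of 19 (CH2NMe2 trans to C8 on the lactone) | CC1(C)O[C@H]2[C@H]3[C@H](CN(C)C)C(=O)O[C@@H]3/C=C(\C)CC/C=C(/C(=O)OC)[C@@H]2O1 | intermediate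
22 | (11R)-11-(trimethylammoniomethyl) iodide of 19 (not isolated) | CC1(C)O[C@H]2[C@H]3[C@H](C[N+](C)(C)C)C(=O)O[C@@H]3/C=C(\C)CC/C=C(/C(=O)OC)[C@@H]2O1.[I-] | intermediate
23 | methyl (1(10)E,4E,6R,7S,8S,9S)-8,9-(isopropylidenedioxy)-germacra-1(10),4,11(13)-trien-12,6-olid-14-oate | CC1(C)O[C@H]2[C@H]3C(=C)C(=O)O[C@@H]3/C=C(\C)CC/C=C(/C(=O)OC)[C@@H]2O1 | intermediate
24 | methyl (1(10)E,4E,6R,7R,8S,9S)-8,9-dihydroxygermacra-1(10),4,11(13)-trien-12,6-olid-14-oate | O[C@H]1[C@H]2C(=C)C(=O)O[C@@H]2/C=C(\C)CC/C=C(/C(=O)OC)[C@@H]1O | intermediate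
25 | methyl (1(10)E,4E,6R,7R,8S,9S)-9-acetoxy-8-hydroxygermacra-1(10),4,11(13)-trien-12,6-olid-14-oate | O[C@H]1[C@H]2C(=C)C(=O)O[C@@H]2/C=C(\C)CC/C=C(/C(=O)OC)[C@@H]1OC(C)=O | intermediate
26 | methyl 2-(hydroxymethyl)acrylate | C=C(CO)C(=O)OC | starting material
27 | methyl 2-[(tert-butyldimethylsilyloxy)methyl]acrylate | C=C(CO[Si](C)(C)C(C)(C)C)C(=O)OC | intermediate
28 | 2-[(tert-butyldimethylsilyloxy)methyl]acrylic acid | C=C(CO[Si](C)(C)C(C)(C)C)C(=O)O | intermediate
29 | 2-[(tert-butyldimethylsilyloxy)methyl]acrylic 2,4,6-trichlorobenzoic anhydride (not isolated) | C=C(CO[Si](C)(C)C(C)(C)C)C(=O)OC(=O)c1c(Cl)cc(Cl)cc1Cl | intermediate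
30 | methyl (1(10)E,4E,6R,7S,8S,9S)-9-acetoxy-8-{2-[(tert-butyldimethylsilyloxy)methyl]acryloyloxy}germacra-1(10),4,11(13)-trien-12,6-olid-14-oate | C=C(CO[Si](C)(C)C(C)(C)C)C(=O)O[C@H]1[C@H]2C(=C)C(=O)O[C@@H]2/C=C(\C)CC/C=C(/C(=O)OC)[C@@H]1OC(C)=O | intermediate
31 | CNP0291058.1, methyl (1(10)E,4E,6R,7S,8S,9S)-9-acetoxy-8-[2-(hydroxymethyl)acryloyloxy]germacra-1(10),4,11(13)-trien-12,6-olid-14-oate | C=C(CO)C(=O)O[C@H]1[C@H]2C(=C)C(=O)O[C@@H]2/C=C(\C)CC/C=C(/C(=O)OC)[C@@H]1OC(C)=O | target

**Step count and risks**

Total steps: 21. Longest linear sequence: 18 (steps 1–5, 7–17, 20, 21).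

Steps most likely to fail:

1. Step 13. The C9 radical or the alkenylnickel may be quenched (hydrodecarboxylation, hydrodeiodination) or may couple between molecules before the ring closes, or the bond may form on the face cis to C7. The fallback reverses the order of the two decarboxylative bond formations and uses known reaction types. It sets out from 10 and 12 and comes back at 19. Butenolide 10 is desilylated with HF·pyridine to the hydroxy butenolide F1, oxidised with Dess–Martin periodinane to the aldehyde butenolide F2, and olefinated with the iodinated ylide to the butenolide (Z)-iodoenoate F3. Acid 12 is converted with N-hydroxyphthalimide and DIC into the tartrate monoester phthalimide ester F4. F3 and F4 are joined by the known intermolecular nickel-electrocatalysed decarboxylative alkenylation, run with a high nickel loading so that capture at nickel outruns addition to the butenolide, to give the C9–C10-linked trans-dioxolane diester F5. Me3SnOH then frees the C8 acid F6, and the ten-membered ring is closed at C7–C8 by an intramolecular photoredox decarboxylative Giese addition to the butenolide at high dilution, giving 19. Facial selectivity at C7 and C8 would then rest on the trans-fused bicycles being the less strained ones.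

2. Step 17. Acyl transfer may go to O8 instead of O9, both hydroxyls may be acetylated, or the acetyl group may migrate. The fallback sets out from 24 and comes back at 25. The diol is converted with MeC(OMe)3 and PPTS into the cyclic methyl orthoacetate F7, which is opened with aqueous acetic acid. Here the site is decided by which C–O bond of the hemiorthoester breaks (the bond to the more accessible, better leaving oxygen), not by which hydroxyl is the better nucleophile. The acetate therefore stays on the oxygen that direct acylation avoids, so the preference is complementary.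

3. Step 14. The amide base may deprotonate C2 (γ to the enoate), which would open a vinylogous elimination of O9, or the lactone enolate may undergo Michael-type reactions. The fallback sets out from 19 and comes back at 23. The lactone is carboxylated at C11 with MeOMgOCO2Me in DMF at 120–130 °C through the chelated magnesium enolate, without amide base, to give the 11-carboxy lactone F8. F8 undergoes decarboxylative Mannich methylenation with aqueous formaldehyde and diethylamine in AcOH/NaOAc to give 23.

**Further compounds**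

F1 | step 13 | (5S)-5-[(1E)-5-hydroxy-2-methylpent-1-en-1-yl]furan-2(5H)-one | O=C1C=C[C@H](O1)/C=C(\C)CCCO
F2 | step 13 | (E)-4-methyl-5-[(2S)-5-oxo-2,5-dihydrofuran-2-yl]pent-4-enal | O=C1C=C[C@H](O1)/C=C(\C)CCC=O
F3 | step 13 | methyl (2Z,6E)-2-iodo-6-methyl-7-[(2S)-5-oxo-2,5-dihydrofuran-2-yl]hepta-2,6-dienoate | O=C1C=C[C@H](O1)/C=C(\C)CC/C=C(\I)C(=O)OC
F4 | step 13 | 4-(1,3-dioxoisoindolin-2-yl) 5-methyl (4R,5R)-2,2-dimethyl-1,3-dioxolane-4,5-dicarboxylate | COC(=O)[C@@H]1OC(C)(C)O[C@H]1C(=O)ON1C(=O)c2ccccc2C1=O
F5 | step 13 | methyl (4R,5S)-5-[(1E,5E)-1-(methoxycarbonyl)-5-methyl-6-[(2S)-5-oxo-2,5-dihydrofuran-2-yl]hexa-1,5-dien-1-yl]-2,2-dimethyl-1,3-dioxolane-4-carboxylate | COC(=O)[C@@H]1OC(C)(C)O[C@H]1/C(C(=O)OC)=C\CC/C(C)=C/[C@@H]2C=CC(=O)O2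
F6 | step 13 | (4R,5S)-5-[(1E,5E)-1-(methoxycarbonyl)-5-methyl-6-[(2S)-5-oxo-2,5-dihydrofuran-2-yl]hexa-1,5-dien-1-yl]-2,2-dimethyl-1,3-dioxolane-4-carboxylic acid | OC(=O)[C@@H]1OC(C)(C)O[C@H]1/C(C(=O)OC)=C\CC/C(C)=C/[C@@H]2C=CC(=O)O2
F7 | step 17 | 8,9-O-(1-methoxyethylidene) derivative of 24 (cyclic methyl orthoacetate, both epimers at the orthoester carbon) | COC1(C)O[C@H]2[C@H]3C(=C)C(=O)O[C@@H]3/C=C(\C)CC/C=C(/C(=O)OC)[C@@H]2O1
F8 | step 14 | 11-carboxy derivative of 19 (drawn with CO2H trans to C8; epimerisable centre) | CC1(C)O[C@H]2[C@H]3[C@H](C(=O)O)C(=O)O[C@@H]3/C=C(\C)CC/C=C(/C(=O)OC)[C@@H]2O1
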